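I chose to rank the four flasks by how much target can survive at each temperature, not by how fast the substrate goes. They are charged alike and stopped at the same time, so temperature is what separates them.

| setting | Saturday's | Wednesday's | teal | blue | amber | ochre |
|---|---|---|---|---|---|---|
| substrate | 0.42 M | 0.66 M | 0.30 M | 0.30 M | 0.30 M | 0.30 M |
| reagent | 0.60 M | 0.60 M | 0.600 M | 0.600 M | 0.600 M | 0.600 M |
| temperature | 85 °C | 118 °C | 130 °C | 70 °C | 110 °C | 90 °C |
| remark | run made earlier | run made earlier |  |  |  |  |
| time |  |  | 6.0 d | 6.0 d | 6.0 d | 6.0 d |

| run | time / d | target / % | substrate / % |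
|---|---|---|---|
| Saturday's | 5.00 | 24 | 34 |
| Saturday's | 8.00 | 25 | 27 |
| Saturday's | 10.0 | 23 | 21 |
| Saturday's | 15.0 | 22 | 14 |
| Saturday's | 25.0 | 20 | 11 |
| Saturday's | 40.0 | 14 | 7 |
| Saturday's | 60.0 | 8 | 2 |
| Wednesday's | 0.833 | 10 | 21 |
| Wednesday's | 1.67 | 8 | 14 |
| Wednesday's | 2.08 | 4 | 11 |
| Wednesday's | 3.00 | 1 | 11 |
| Wednesday's | 5.00 | 7 | 10 |
| Wednesday's | 8.00 | 1 | 12 |
| Wednesday's | 10.0 | 3 | 10 |

(scatter of a reading: 2 percentage points)



- the flask that comes out highest in amount of target, in percent of the substrate charged, or "all alike" when all lie within 1.5 percentage points (teal / blue / amber / ochre / all alike)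
- target at the end, in percent of the substrate charged, teal
- target at the end, in percent of the substrate charged, blue
- target at the end, in percent of the substrate charged, amber
- target at the end, in percent of the substrate charged, ochre

The runs seem to contradict each other. At 5.00 d, Wednesday's hotter flask had less substrate left than Saturday's, 10% against 34%, yet its last 4 target readings average 3.00%, less than Saturday's 24%.

Saturday's tail clears this up. There c(target) multiplied by time read 50.4 M·h, 56.4 M·h and 48.4 M·h while time grew 2.40-fold. A second-order loss behaves this way, though the scatter allows a first-order tail, so I froze it as a working rule. I call this product the holding number, 51.7 M·h on Saturday; Wednesday's last 4 readings give 181 M·min. Divided by time, it gives an estimate of target in the tail of a run, which I call the tail figure; it is no bound. At 5.00 d Saturday's tail figure was 103% of the charge, more than the reading of 24%, so I took that flask to be still short of its tail, while Wednesday's at 5.00 d was 3.80%, against the 3.00% average of its last readings.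

Drawing the logarithm of the holding number as a straight line in temperature through the two runs, and beyond them for blue and teal, I reckoned tail figures at 6.0 d of 436% for blue, 77.8% for ochre, 13.9% for amber and 2.48% for teal. I therefore expected ochre to lead, and I took blue's figure, more than the charge, as the sign of a flask still short of its tail.

The forecast named ochre, with teal 1%, blue 12%, amber 5% and ochre 28%; of amber it said “conversion is complete, but target has mostly decayed”.

The flasks gave teal 0.522%, blue 5.39%, amber 5.48% and ochre 26.1%, so ochre came highest.

    substrate + reagent ⇌ intermediate (K = 2.80 /M, k = 0.0702 /M/h, Ea = 105 kJ/mol, ΔH = 48.0 kJ/mol)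
    intermediate ⇌ target + by-product (K = 0.320 M, k = 0.0256 /h, Ea = 123 kJ/mol, ΔH = −24.0 kJ/mol)
    target ⇌ isomer of the product (K = 0.364, k = 0.0253 /h, Ea = 112 kJ/mol, ΔH = 0 kJ/mol)
    intermediate → side product (k = 0.0197 /h, Ea = 126 kJ/mol)
    (constants at 90 °C)

Amber's holding number read 136 M·min, 142 M·min and 135 M·min at 3.00 d, 6.00 d and 60.0 d. In teal, the relaxation half-life of target with isomer of the product by that step alone, 0.184 h, is shorter than the 6.0 d run. At the end, teal held 0.522% target beside 0.190% isomer of the product. The flask like teal at 105 °C gave 9.63%, less than its reckoned tail figure of 21.4%.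

(Readings and results are calculated for substances that don't exist; the scatter is artificial.)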